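**Plan**

Numbering: ring C1 (C=O), C2 (bears CH2OAc), C3, C4 (CHOH), C5 and C6 (oxirane, C5 quaternary); chain C1'–C12'. The retrosynthesis cuts C1'–C2' (chain off, C1' taken through the ketone), then C2–CH2OAc and C2=C3, then C5–C6 together with C6–O, then C3–C4; in the chain it cuts C5'–C6' and C10'=C11'.
Enabling feature: C1(=O)–C6–C5 is an α,β-epoxy ketone inside the six-membered ring and C5 lies 1,5 to C1 through C2–C3–C4. An α-chloro enolate at C6 and a ketone at C5 can therefore close the carbocycle and then the oxirane in one operation (Darzens annulation). A 1,3-dioxane ring over O4–C4–C5–C1' is carried as a temporary stereocontrol element.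
Forward: dioxanone (C4, C5, C1') + acrylate (C1–C3) + CH2Cl (C6) → chloro diketone → carbocycle and then oxirane in the same step → C2=C3 and CH2OAc → dioxane opened and C1' oxidised to the aldehyde → chain joined at C1'–C2' → C1' ketone → reduction.
Stereochemistry: C4 from the SAMP auxiliary. C5 and C6 from C4 (cis-fusion onto the dioxane chair, anti-periplanar oxirane closure, C6 epimers converge). C1' from C4–OH-directed hydride delivery (1,3-anti), which also converges the C1' epimers of the coupling. 10'Z from a Wittig reaction with an α-silyloxy ketone, 2'E and 6'E from syn-carboalumination, 4'E from (E)-1,2-dichloroethene.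

Key step: step 5

Remark: the azaenolate of hydrazone 3 is assumed to add to methyl acrylate on the same face on which this hydrazone series is alkylated, which gives (4S); the antipodal auxiliary would serve if the sense were opposite. Compounds 1, 2, 4, 20, 22, 25 and 26 are taken as commercial.

Step 1
Reactants: 1 2,2-dimethyl-1,3-dioxan-5-one; 2 (S)-1-amino-2-(methoxymethyl)pyrrolidine (SAMP)
Product: 3 SAMP hydrazone of 1
Conditions: C6H6, reflux, water separator
Reagents that add atoms: none
Why: Condensation of a ketone with an N,N-dialkylhydrazine (hydrazone formation) is driven by removal of water and installs the chiral auxiliary without creating a stereocentre.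

Step 2
Reactants: 3 SAMP hydrazone of 1; 4 methyl acrylate
Product: 6 methyl 3-[(4S)-2,2-dimethyl-5-{[(2S)-2-(methoxymethyl)pyrrolidin-1-yl]imino}-1,3-dioxan-4-yl]propanoate, via lithium azaenolate 5 (not isolated)
Conditions: t-BuLi, THF, −78 °C; then 4, −100 → −78 °C; AcOH quench
Reagents that add atoms: none
Why: Asymmetric Michael addition of a metalated SAMP hydrazone to an acrylate, in which the rigid lithium azaenolate 5 (lithium held by the methoxymethyl arm) is attacked on one face only, should set C4 as (S).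

Step 3
Reactants: 6 hydrazone methyl ester
Product: 8 1-chloro-4-[(4S)-2,2-dimethyl-5-{[(2S)-2-(methoxymethyl)pyrrolidin-1-yl]imino}-1,3-dioxan-4-yl]butan-2-one, via lithium hemiketal alkoxide 7 (not isolated)
Conditions: ClCH2I, MeLi·LiBr, THF, −78 °C; AcOH quench at −78 °C
Reagents that add atoms: chloroiodomethane ClCI
Why: Chloromethyllithium, generated in the flask by iodine–lithium exchange, should add once to the methyl ester because the tetrahedral lithium alkoxide 7 survives at −78 °C until the acidic quench (ester to α-chloro ketone homologation), while the C5 ketone stays masked as the hydrazone and C4 is untouched.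

Step 4
Reactants: 8 chloromethyl ketone hydrazone
Product: 9 (4S)-4-(4-chloro-3-oxobutyl)-2,2-dimethyl-1,3-dioxan-5-one
Conditions: sat. aq. (CO2H)2, Et2O, rt
Reagents that add atoms: water O
Why: Hydrolytic cleavage of the SAMP hydrazone in the two-phase oxalic acid system is mild enough to leave the acetonide, the α-chloro ketone and the configuration at C4 intact, and it returns the auxiliary as its oxalate.

Step 5
Reactants: 9 (4S)-4-(4-chloro-3-oxobutyl)-2,2-dimethyl-1,3-dioxan-5-one
Product: 12 tricyclic epoxy ketone (4S,5R,6R) [5,6-epoxy-4-hydroxy-5-(hydroxymethyl)cyclohexan-1-one as its 4,1'-O-isopropylidene acetal; C4–O cis to C5–C1'; oxirane oxygen trans to C4–O], via lithium chloro-enolate 10 (not isolated), via lithium chlorohydrin alkoxide 11 (not isolated)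
Conditions: LiN(SiMe3)2 (1.1 equiv), THF, −78 → 0 °C
Reagents that add atoms: none
Why: Kinetic deprotonation of the most acidic position, the ClCH2 group, gives chloro-enolate 10, whose carbon C6 adds to the C5 ketone (intramolecular aldol) to give aldolate 11, and the C5 alkoxide then displaces chloride at C6 by SN2 to form the oxirane. The closest known reaction type is the Darzens condensation of an α-chloro ketone with a ketone, run here intramolecularly, with the ketol-forming stage of a Robinson annulation as the model for the ring closure. The carbocycle closes 6-(enolendo)-exo-trig and the oxirane 3-exo-tet. C5 is controlled by C4 through the temporary ring: in the chair 1,3-dioxan-5-one the tether is equatorial at C4 and the enolate carbon adds along the axial trajectory, which is unhindered because the ring oxygens carry no axial hydrogens, so the aldolate is cis-fused with C5–O trans to C4–O. C6 is controlled by the stereoelectronics of the closure, since only the chlorohydrin with C6–Cl anti-periplanar to C5–O can close and its C6 epimer returns to it by enolisation of the α-chloro ketone or by retro-aldol, so that both converge on the (4S,5R,6R) cis-oxirane. The step needs enolisation at ClCH2 rather than at C2, C4 or C1' and no loss of configuration at C4, which the higher acidity of the α-chloro ketone, the hindered amide base at −78 °C and the fact that C4 stops being enolisable once C5 is sp3 should secure.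

Step 6
Reactants: 12 tricyclic epoxy ketone
Product: 15 tricyclic epoxy enone (4S,5R,6R) [5,6-epoxy-4-hydroxy-5-(hydroxymethyl)cyclohex-2-en-1-one as its 4,1'-O-isopropylidene acetal], via lithium enolate 13 (not isolated), via C2 sulfilimine 14 (not isolated)
Conditions: LiN(iPr)2, THF, −78 °C; then PhS(Cl)=NtBu, −78 °C
Reagents that add atoms: none
Why: In this Mukaiyama dehydrogenation the only enolisable position of 12 is C2, its lithium enolate 13 is sulfenylated at C2 by the sulfinimidoyl chloride, and sulfilimine 14 should undergo syn-elimination towards C3 at −78 °C to give the C2=C3 enone without touching the oxirane or the stereocentres.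

Step 7
Reactants: 15 tricyclic epoxy enone
Product: 16 2-(hydroxymethyl) derivative of 15
Conditions: aq. HCHO, DMAP (cat.), THF, rt
Reagents that add atoms: formaldehyde C=O
Why: In this Morita–Baylis–Hillman hydroxymethylation DMAP adds reversibly to C3, the resulting enolate is trapped at C2 by formaldehyde and the catalyst is expelled, which should place the CH2OH group on the α-carbon of the enone under nearly neutral conditions.

Step 8
Reactants: 16 2-(hydroxymethyl) epoxy enone
Product: 17 2-(acetoxymethyl) derivative of 15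
Conditions: Ac2O, pyridine, CH2Cl2, 0 °C
Reagents that add atoms: acetic anhydride CC(=O)OC(C)=O
Why: Acylation of the only free hydroxyl group (primary, allylic) should give the acetate of the target before any other hydroxyl is unmasked.

Step 9
Reactants: 17 acetonide acetate
Product: 18 [(1R,5S,6R)-5-hydroxy-6-(hydroxymethyl)-2-oxo-7-oxabicyclo[4.1.0]hept-3-en-3-yl]methyl acetate
Conditions: AcOH/H2O (4:1), 40 °C
Reagents that add atoms: none
Why: Acid-catalysed hydrolysis of the isopropylidene acetal removes the temporary ring, and dilute acetic acid should spare the acetate and the α,β-epoxy ketone, whose oxirane is deactivated towards acid opening by the carbonyl group.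

Step 10
Reactants: 18 diol acetate
Product: 19 [(1R,5S,6R)-6-formyl-5-hydroxy-2-oxo-7-oxabicyclo[4.1.0]hept-3-en-3-yl]methyl acetate
Conditions: TEMPO (cat.), PhI(OAc)2, CH2Cl2, rt
Reagents that add atoms: none
Why: TEMPO-catalysed oxidation with PhI(OAc)2 is selective for the primary over the secondary alcohol and stops at the aldehyde, which cannot enolise because C5 is quaternary.

Step 11
Reactants: 20 5-iodopent-1-yne
Product: 21 (pent-4-yn-1-yl)triphenylphosphonium iodide
Conditions: PPh3, MeCN, reflux
Reagents that add atoms: triphenylphosphine c1ccc(cc1)P(c1ccccc1)c1ccccc1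
Why: SN2 alkylation of triphenylphosphine by the primary iodide should give the phosphonium salt.

Step 12
Reactants: 21 (pent-4-yn-1-yl)triphenylphosphonium iodide; 22 1-[(tert-butyldimethylsilyl)oxy]propan-2-one
Product: 24 (Z)-tert-butyldimethyl[(2-methylhept-2-en-6-yn-1-yl)oxy]silane, via phosphorus ylide 23 (not isolated)
Conditions: KN(SiMe3)2 (1.0 equiv), THF, −78 → 0 °C; then 22, −78 °C → rt
Reagents that add atoms: none
Why: The Wittig reaction of a non-stabilised ylide with an α-silyloxy ketone is a combination known to give the Z-trisubstituted allylic ether (chain cis to CH2O) with high selectivity, and one equivalent of base should deprotonate the phosphonium salt in preference to the alkyne.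

Step 13
Reactants: 25 (E)-1,2-dichloroethene; 26 ethynyltrimethylsilane
Product: 27 (E)-(4-chlorobut-3-en-1-yn-1-yl)trimethylsilane
Conditions: Pd(PPh3)4 (cat.), CuI (cat.), n-BuNH2, Et2O, rt, 25 in excess
Reagents that add atoms: none
Why: Sonogashira coupling of the alkyne with an excess of the dichloroalkene should stop at the mono-coupled chloroenyne and retain the E geometry.

Step 14
Reactants: 24 (Z)-enyne silyl ether; 27 (E)-chloroenyne
Product: 29 tert-butyldimethyl{[(2Z,6E,8E)-2,6-dimethyl-11-(trimethylsilyl)undeca-2,6,8-trien-10-yn-1-yl]oxy}silane, via alkenylalane 28 (not isolated)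
Conditions: AlMe3, Cp2ZrCl2 (cat.), CH2Cl2, 0 °C → rt; then 27, ZnCl2, Pd(PPh3)4 (cat.), THF, rt
Reagents that add atoms: trimethylaluminium C[Al](C)C
Why: Zirconium-catalysed carboalumination adds methyl and aluminium syn across the terminal alkyne with aluminium at the terminus (E-alkenylalane 28), and palladium-catalysed cross-coupling of this alane through zinc (Negishi coupling) with the activated alkenyl chloride proceeds with retention at both sp2 carbons, which should fix 6'E and 4'E.

Step 15
Reactants: 29 silylated trienyne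
Product: 30 tert-butyl{[(2Z,6E,8E)-2,6-dimethylundeca-2,6,8-trien-10-yn-1-yl]oxy}dimethylsilane
Conditions: K2CO3 (cat.), MeOH, rt
Reagents that add atoms: none
Why: Methanolysis of the alkynyl–silicon bond with catalytic carbonate (protodesilylation) should leave the allylic tert-butyldimethylsilyl ether and the triene untouched.

Step 16
Reactants: 30 terminal trienyne
Product: 32 tert-butyl{[(2Z,6E,8E,10E)-11-iodo-2,6,10-trimethylundeca-2,6,8,10-tetraen-1-yl]oxy}dimethylsilane, via alkenylalane 31 (not isolated)
Conditions: AlMe3, Cp2ZrCl2 (cat.), CH2Cl2, rt; then I2, THF, −30 °C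
Reagents that add atoms: trimethylaluminium C[Al](C)C; iodine II
Why: A second zirconium-catalysed syn-carboalumination, now of the conjugated dienyne, followed by iodinolysis of the alkenyl–aluminium bond with retention should give the (E)-2-methylalkenyl iodide (2'E).

Step 17
Reactants: 19 epoxy aldehyde; 32 tetraenyl iodide
Product: 34 [(1R,5S,6R)-6-[(1RS,2E,4E,6E,10Z)-12-{[tert-butyl(dimethyl)silyl]oxy}-1-hydroxy-3,7,11-trimethyldodeca-2,4,6,10-tetraen-1-yl]-5-hydroxy-2-oxo-7-oxabicyclo[4.1.0]hept-3-en-3-yl]methyl acetate (both C1' epimers), via alkenylchromium dichloride 33 (not isolated)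
Conditions: CrCl2 (excess), NiCl2 (cat.), DMSO, rt
Reagents that add atoms: none
Why: In this Nozaki–Hiyama–Kishi coupling the alkenylchromium reagent 33, formed through nickel catalysis, should add to the aldehyde in the presence of the enone, the acetate, the oxirane and the free hydroxyl, and the configuration at C1' is deliberately left open because both epimers are carried into the same ketone.

Step 18
Reactants: 34 coupled carbinol (C1' epimers)
Product: 35 [(1R,5S,6R)-6-[(2E,4E,6E,10Z)-12-{[tert-butyl(dimethyl)silyl]oxy}-3,7,11-trimethyldodeca-2,4,6,10-tetraenoyl]-5-hydroxy-2-oxo-7-oxabicyclo[4.1.0]hept-3-en-3-yl]methyl acetate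
Conditions: DDQ, CH2Cl2/pH 7 buffer, 0 °C
Reagents that add atoms: none
Why: DDQ oxidises by hydride abstraction and should therefore pick the trienyl carbinol at C1', whose cation is conjugated, over the C4 hydroxyl next to the electron-poor enone, so that both C1' epimers converge on one trienone.

Step 19
Reactants: 35 silylated trienone
Product: 36 [(1R,5S,6R)-5-hydroxy-6-[(2E,4E,6E,10Z)-12-hydroxy-3,7,11-trimethyldodeca-2,4,6,10-tetraenoyl]-2-oxo-7-oxabicyclo[4.1.0]hept-3-en-3-yl]methyl acetate
Conditions: HF·pyridine, pyridine, THF, 0 °C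
Reagents that add atoms: none
Why: Fluoride-mediated cleavage of the primary silyl ether with buffered HF·pyridine, done at the ketone stage so that no acid-labile trienyl carbinol is present, should leave the acetate and the oxirane intact.

Step 20
Reactants: 36 trienone diol
Product: 38 [(1R,5S,6R)-6-[(1S,2E,4E,6E,10Z)-1,12-dihydroxy-3,7,11-trimethyldodeca-2,4,6,10-tetraen-1-yl]-5-hydroxy-2-oxo-7-oxabicyclo[4.1.0]hept-3-en-3-yl]methyl acetate (target), via C4 alkoxyborohydride 37 (not isolated)
Conditions: Me4NBH(OAc)3, MeCN/AcOH (1:1), −30 °C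
Reagents that add atoms: none
Why: In this Evans–Saksena reduction the C4 hydroxyl exchanges onto boron (37) and delivers hydride intramolecularly to the C1' ketone through a chair-like six-membered transition state with the trienyl group equatorial, which should give the 1,3-anti diol, that is (1'S), while the ring enone, which has no hydroxyl within reach, is not reduced.

**Compound list**

1 | 2,2-dimethyl-1,3-dioxan-5-one | CC1(C)OCC(=O)CO1 | starting material
2 | (S)-1-amino-2-(methoxymethyl)pyrrolidine (SAMP) | COC[C@@H]1CCCN1N | starting material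
3 | (2S)-N-(2,2-dimethyl-1,3-dioxan-5-ylidene)-2-(methoxymethyl)pyrrolidin-1-amine | COC[C@@H]1CCCN1N=C1COC(C)(C)OC1 | intermediate
4 | methyl acrylate | COC(=O)C=C | starting material
5 | lithium azaenolate of 3 | COC[C@@H]1CCCN1[N-]C1=COC(C)(C)OC1.[Li+] | intermediate
6 | methyl 3-[(4S)-2,2-dimethyl-5-{[(2S)-2-(methoxymethyl)pyrrolidin-1-yl]imino}-1,3-dioxan-4-yl]propanoate (C=N geometry not defined) | COC(=O)CC[C@@H]1OC(C)(C)OCC1=NN1CCC[C@H]1COC | intermediate
7 | lithium hemiketal alkoxide from 6 and chloromethyllithium | ClCC([O-])(OC)CC[C@@H]1OC(C)(C)OCC1=NN1CCC[C@H]1COC.[Li+] | intermediate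
8 | 1-chloro-4-[(4S)-2,2-dimethyl-5-{[(2S)-2-(methoxymethyl)pyrrolidin-1-yl]imino}-1,3-dioxan-4-yl]butan-2-one | ClCC(=O)CC[C@@H]1OC(C)(C)OCC1=NN1CCC[C@H]1COC | intermediate
9 | (4S)-4-(4-chloro-3-oxobutyl)-2,2-dimethyl-1,3-dioxan-5-one | ClCC(=O)CC[C@@H]1OC(C)(C)OCC1=O | intermediate
10 | lithium chloro-enolate of 9 (enolate geometry not defined) | [Li+].[O-]C(=CCl)CC[C@@H]1OC(C)(C)OCC1=O | intermediate
11 | lithium chlorohydrin alkoxide: cis-fused aldolate, C5–O trans to C4–O, C6–Cl trans to C5–O | C1C[C@@H]2OC(C)(C)OC[C@]2([O-])[C@H](Cl)C1=O.[Li+] | intermediate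
12 | tricyclic epoxy ketone: (4S,5R,6R)-5,6-epoxy-4-hydroxy-5-(hydroxymethyl)cyclohexan-1-one 4,1'-O-isopropylidene acetal | C1C[C@@H]2OC(C)(C)OC[C@@]23O[C@H]3C1=O | intermediate
13 | lithium enolate of 12 (C1=C2) | [Li+].[O-]C1=CC[C@@H]2OC(C)(C)OC[C@@]23O[C@@H]13 | intermediate
14 | 2-(N-tert-butyl-S-phenylsulfinimidoyl) derivative of 12 (C2 and S not defined) | CC(C)(C)N=S(c1ccccc1)C1C[C@@H]2OC(C)(C)OC[C@@]23O[C@H]3C1=O | intermediate
15 | tricyclic epoxy enone: (4S,5R,6R)-5,6-epoxy-4-hydroxy-5-(hydroxymethyl)cyclohex-2-en-1-one 4,1'-O-isopropylidene acetal | C1=C[C@@H]2OC(C)(C)OC[C@@]23O[C@H]3C1=O | intermediate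
16 | 2-(hydroxymethyl) derivative of 15 | OCC1=C[C@@H]2OC(C)(C)OC[C@@]23O[C@H]3C1=O | intermediate
17 | 2-(acetoxymethyl) derivative of 15 | CC(=O)OCC1=C[C@@H]2OC(C)(C)OC[C@@]23O[C@H]3C1=O | intermediate
18 | [(1R,5S,6R)-5-hydroxy-6-(hydroxymethyl)-2-oxo-7-oxabicyclo[4.1.0]hept-3-en-3-yl]methyl acetate | CC(=O)OCC1=C[C@H](O)[C@@]2(CO)O[C@H]2C1=O | intermediate
19 | [(1R,5S,6R)-6-formyl-5-hydroxy-2-oxo-7-oxabicyclo[4.1.0]hept-3-en-3-yl]methyl acetate | CC(=O)OCC1=C[C@H](O)[C@@]2(C=O)O[C@H]2C1=O | intermediate
20 | 5-iodopent-1-yne | C#CCCCI | starting material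
21 | (pent-4-yn-1-yl)triphenylphosphonium iodide | C#CCCC[P+](c1ccccc1)(c1ccccc1)c1ccccc1.[I-] | intermediate
22 | 1-[(tert-butyldimethylsilyl)oxy]propan-2-one | CC(=O)CO[Si](C)(C)C(C)(C)C | starting material
23 | (pent-4-yn-1-ylidene)triphenylphosphorane | C#CCCC=P(c1ccccc1)(c1ccccc1)c1ccccc1 | intermediate
24 | (Z)-tert-butyldimethyl[(2-methylhept-2-en-6-yn-1-yl)oxy]silane | C#CCC/C=C(/C)CO[Si](C)(C)C(C)(C)C | intermediate
25 | (E)-1,2-dichloroethene | Cl/C=C/Cl | starting material
26 | ethynyltrimethylsilane | C[Si](C)(C)C#C | starting material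
27 | (E)-(4-chlorobut-3-en-1-yn-1-yl)trimethylsilane | C[Si](C)(C)C#C/C=C/Cl | intermediate
28 | [(1E,5Z)-7-{[tert-butyl(dimethyl)silyl]oxy}-2,6-dimethylhepta-1,5-dien-1-yl]dimethylalane | C[Al](C)/C=C(\C)CC/C=C(/C)CO[Si](C)(C)C(C)(C)C | intermediate
29 | tert-butyldimethyl{[(2Z,6E,8E)-2,6-dimethyl-11-(trimethylsilyl)undeca-2,6,8-trien-10-yn-1-yl]oxy}silane | C[Si](C)(C)C#C/C=C/C=C(\C)CC/C=C(/C)CO[Si](C)(C)C(C)(C)C | intermediate
30 | tert-butyl{[(2Z,6E,8E)-2,6-dimethylundeca-2,6,8-trien-10-yn-1-yl]oxy}dimethylsilane | C#C/C=C/C=C(\C)CC/C=C(/C)CO[Si](C)(C)C(C)(C)C | intermediate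
31 | [(1E,3E,5E,9Z)-11-{[tert-butyl(dimethyl)silyl]oxy}-2,6,10-trimethylundeca-1,3,5,9-tetraen-1-yl]dimethylalane | C[Al](C)/C=C(C)/C=C/C=C(\C)CC/C=C(/C)CO[Si](C)(C)C(C)(C)C | intermediate
32 | tert-butyl{[(2Z,6E,8E,10E)-11-iodo-2,6,10-trimethylundeca-2,6,8,10-tetraen-1-yl]oxy}dimethylsilane | I/C=C(C)/C=C/C=C(\C)CC/C=C(/C)CO[Si](C)(C)C(C)(C)C | intermediate
33 | alkenylchromium dichloride from 32 | Cl[Cr](Cl)/C=C(C)/C=C/C=C(\C)CC/C=C(/C)CO[Si](C)(C)C(C)(C)C | intermediate
34 | [(1R,5S,6R)-6-[(1RS,2E,4E,6E,10Z)-12-{[tert-butyl(dimethyl)silyl]oxy}-1-hydroxy-3,7,11-trimethyldodeca-2,4,6,10-tetraen-1-yl]-5-hydroxy-2-oxo-7-oxabicyclo[4.1.0]hept-3-en-3-yl]methyl acetate | CC(=O)OCC1=C[C@H](O)[C@@]2(C(O)/C=C(C)/C=C/C=C(\C)CC/C=C(/C)CO[Si](C)(C)C(C)(C)C)O[C@H]2C1=O | intermediate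
35 | [(1R,5S,6R)-6-[(2E,4E,6E,10Z)-12-{[tert-butyl(dimethyl)silyl]oxy}-3,7,11-trimethyldodeca-2,4,6,10-tetraenoyl]-5-hydroxy-2-oxo-7-oxabicyclo[4.1.0]hept-3-en-3-yl]methyl acetate | CC(=O)OCC1=C[C@H](O)[C@@]2(C(=O)/C=C(C)/C=C/C=C(\C)CC/C=C(/C)CO[Si](C)(C)C(C)(C)C)O[C@H]2C1=O | intermediate
36 | [(1R,5S,6R)-5-hydroxy-6-[(2E,4E,6E,10Z)-12-hydroxy-3,7,11-trimethyldodeca-2,4,6,10-tetraenoyl]-2-oxo-7-oxabicyclo[4.1.0]hept-3-en-3-yl]methyl acetate | CC(=O)OCC1=C[C@H](O)[C@@]2(C(=O)/C=C(C)/C=C/C=C(\C)CC/C=C(/C)CO)O[C@H]2C1=O | intermediate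
37 | tetramethylammonium C4-O-diacetoxyborohydride of 36 | CC(=O)OCC1=C[C@H](O[BH-](OC(C)=O)OC(C)=O)[C@@]2(C(=O)/C=C(C)/C=C/C=C(\C)CC/C=C(/C)CO)O[C@H]2C1=O.C[N+](C)(C)C | intermediate
38 | [(1R,5S,6R)-6-[(1S,2E,4E,6E,10Z)-1,12-dihydroxy-3,7,11-trimethyldodeca-2,4,6,10-tetraen-1-yl]-5-hydroxy-2-oxo-7-oxabicyclo[4.1.0]hept-3-en-3-yl]methyl acetate | CC(=O)OCC1=C[C@H](O)[C@@]2([C@@H](O)/C=C(C)/C=C/C=C(\C)CC/C=C(/C)CO)O[C@H]2C1=O | target

**Step count and risks**

Total steps: 20. Longest linear sequence: 14 steps (steps 1–10 and 17–20); the chain fragment takes steps 11–16.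

Steps most likely to fail:

1. Step 5. The configuration at C4 could erode by enolisation of the dioxanone before the ring closes, or the enolate could add to the other face of C5 (trans-fused aldolate), which would end in the oxirane syn to C4–O. The fallback makes C5–C6 by aldol condensation and adds the oxirane oxygen afterwards. It sets out from 9: reductive dechlorination (Zn, AcOH) would give the methyl ketone (4S)-2,2-dimethyl-4-(3-oxobutyl)-1,3-dioxan-5-one F1. Amine-catalysed intramolecular aldol addition (pyrrolidine, AcOH) would give the ketol (8aS)-4a-hydroxy-2,2-dimethylhexahydro-4H-1,3-benzodioxin-6(5H)-one F2, and dehydration in the same flask the bicyclic enone (8aS)-2,2-dimethyl-8,8a-dihydro-4H-1,3-benzodioxin-6(7H)-one F3. Nucleophilic epoxidation of F3 (t-BuOOH, DBU, Weitz–Scheffer type), expected from the face opposite the allylic C4–O bond, would deliver 12, where the route is rejoined.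

2. Step 17. Divalent chromium could reduce the α,β-epoxy ketone (or the epoxy aldehyde) in competition with the carbonyl addition. The fallback makes the C1'–C2' bond at the ketone level by palladium-catalysed acyl coupling. It sets out from 19 and 32: chlorite oxidation of 19 (NaClO2, NaH2PO4, 2-methylbut-2-ene) would give (1R,5S,6R)-3-(acetoxymethyl)-5-hydroxy-2-oxo-7-oxabicyclo[4.1.0]hept-3-ene-6-carboxylic acid F4, and ethanethiol with a carbodiimide would convert it into the S-ethyl thioester F5. Iodide 32 would be taken by iodine–lithium exchange (t-BuLi, −78 °C) to the alkenyllithium F6 and with ZnCl2 to the alkenylzinc chloride F7. Fukuyama coupling of F5 with F7 (PdCl2(PPh3)2 cat.) would give trienone 35 directly, so the route is rejoined at 35 and step 18 is not needed.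

3. Step 20. The internal hydride delivery could show poor facial selectivity because the six-membered transition state is constrained by the ring, or non-directed reduction could compete. The fallback sets C1' by reagent control in the C–C bond formation instead of by reduction. It sets out from 19 and 32: a Nozaki–Hiyama–Kishi coupling run with CrCl2 complexed to a chiral sulfonamide ligand (asymmetric variant, NiCl2 cat., MeCN, the ligand antipode that favours the (1'S) adduct) would give the (1'S) silyl ether of the target F8. HF·pyridine would then remove the silyl group and give 38, where the route ends.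

Further compounds
F1 | step 5 | (4S)-2,2-dimethyl-4-(3-oxobutyl)-1,3-dioxan-5-one | CC(=O)CC[C@@H]1OC(C)(C)OCC1=O
F2 | step 5 | (8aS)-4a-hydroxy-2,2-dimethylhexahydro-4H-1,3-benzodioxin-6(5H)-one (either configuration at C4a) | O=C1CC[C@@H]2OC(C)(C)OCC2(O)C1
F3 | step 5 | (8aS)-2,2-dimethyl-8,8a-dihydro-4H-1,3-benzodioxin-6(7H)-one | O=C1C=C2COC(C)(C)O[C@H]2CC1
F4 | step 17 | (1R,5S,6R)-3-(acetoxymethyl)-5-hydroxy-2-oxo-7-oxabicyclo[4.1.0]hept-3-ene-6-carboxylic acid | CC(=O)OCC1=C[C@H](O)[C@@]2(C(=O)O)O[C@H]2C1=O
F5 | step 17 | S-ethyl (1R,5S,6R)-3-(acetoxymethyl)-5-hydroxy-2-oxo-7-oxabicyclo[4.1.0]hept-3-ene-6-carbothioate | CC(=O)OCC1=C[C@H](O)[C@@]2(C(=O)SCC)O[C@H]2C1=O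
F6 | step 17 | [(1E,3E,5E,9Z)-11-{[tert-butyl(dimethyl)silyl]oxy}-2,6,10-trimethylundeca-1,3,5,9-tetraen-1-yl]lithium | [Li]/C=C(C)/C=C/C=C(\C)CC/C=C(/C)CO[Si](C)(C)C(C)(C)C
F7 | step 17 | [(1E,3E,5E,9Z)-11-{[tert-butyl(dimethyl)silyl]oxy}-2,6,10-trimethylundeca-1,3,5,9-tetraen-1-yl]zinc chloride | Cl[Zn]/C=C(C)/C=C/C=C(\C)CC/C=C(/C)CO[Si](C)(C)C(C)(C)C
F8 | step 20 | [(1R,5S,6R)-6-[(1S,2E,4E,6E,10Z)-12-{[tert-butyl(dimethyl)silyl]oxy}-1-hydroxy-3,7,11-trimethyldodeca-2,4,6,10-tetraen-1-yl]-5-hydroxy-2-oxo-7-oxabicyclo[4.1.0]hept-3-en-3-yl]methyl acetate | CC(=O)OCC1=C[C@H](O)[C@@]2([C@@H](O)/C=C(C)/C=C/C=C(\C)CC/C=C(/C)CO[Si](C)(C)C(C)(C)C)O[C@H]2C1=O
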